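## Retrosynthetic overview

- Target ← tert-butyl ester ← exocyclic C8=C17 methylene dienone (face-selective hydrogenation sets C8) ← Δ5-7-ketone, after allylic oxidation and excision of a C1 isopropenyl control group.
- Ring B ← Diels–Alder reaction of a ring A 1-vinylcyclohexene (C10=C5–C6=C7) with a 2-alkylacrolein (C8=C9; its CHO later becomes the C20 methyl). This sets C9 and C10.
- Diene ← (S)-carvone: the reductive aldol with formaldehyde sets C4, then enol triflate and vinylation.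
- Dienophile ← (R)-citronellic acid (C13 bought): ozonolysis, one-carbon homologation, α-methylenation.
- Ring order: ring A is bought with carvone; ring B is closed by the cycloaddition.

Assumption: positions are cited with halimane locants (decalin C1–C10, side chain C11–C16 with C15 the acid carbon, C17 on C8, C18 = CH2OAc and C19 = CH3 on C4, C20 on C9); α is the face of H-10 in the target.

## Route

Step 1
Reactants: 1 (S)-(+)-carvone
Product: 3 (2S,5S)-2-(hydroxymethyl)-2-methyl-5-(prop-1-en-2-yl)cyclohexan-1-one, via lithium enolate 2 (not isolated)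
Conditions: LiBH(s-Bu)3, THF, −78 °C; then anhydrous CH2O in THF, −78 → −40 °C; AcOH quench
Reagents that add atoms: formaldehyde, C=O
Why: Reductive aldol reaction: conjugate hydride addition gives the enolate regiospecifically, and formaldehyde adds axially to the chair-like enolate with the isopropenyl group equatorial, so CH2OH enters cis to isopropenyl and sets the quaternary carbon (future C4); the minor epimer is removed by chromatography.

Step 2
Reactants: 3 (2S,5S)-2-(hydroxymethyl)-2-methyl-5-(prop-1-en-2-yl)cyclohexan-1-one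
Product: 4 [(1S,4S)-1-methyl-2-oxo-4-(prop-1-en-2-yl)cyclohexyl]methyl acetate
Conditions: Ac2O, pyridine, DMAP (cat.), CH2Cl2, 0 °C → rt
Reagents that add atoms: acetic anhydride, CC(=O)OC(C)=O
Why: Simple O-acylation of the primary alcohol installs the final C18 acetate early and blocks retro-aldol loss of formaldehyde.

Step 3
Reactants: 4 [(1S,4S)-1-methyl-2-oxo-4-(prop-1-en-2-yl)cyclohexyl]methyl acetate
Product: 5 [(1S,4S)-1-methyl-4-(prop-1-en-2-yl)-2-(trifluoromethanesulfonyloxy)cyclohex-2-en-1-yl]methyl acetate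
Conditions: Tf2O, 2,6-di-tert-butyl-4-methylpyridine, CH2Cl2, 0 °C → rt
Reagents that add atoms: trifluoromethanesulfonic anhydride, FC(F)(F)S(=O)(=O)OS(=O)(=O)C(F)(F)F
Why: Enol triflate formation under non-basic conditions; the ketone can enolise only toward the CH2 (future C10) because the other α-carbon is quaternary, and no enolate is formed that could take the acetyl group.

Step 4
Reactants: 5 [(1S,4S)-1-methyl-4-(prop-1-en-2-yl)-2-(trifluoromethanesulfonyloxy)cyclohex-2-en-1-yl]methyl acetate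
Product: 6 [(1R,4S)-2-ethenyl-1-methyl-4-(prop-1-en-2-yl)cyclohex-2-en-1-yl]methyl acetate
Conditions: CH2=CHSnBu3, Pd(PPh3)4 (5 mol %), LiCl, THF, reflux
Reagents that add atoms: tributyl(vinyl)stannane, CCCC[Sn](CCCC)(CCCC)C=C
Why: Stille coupling of a hindered cyclohexenyl triflate under neutral conditions gives the s-cis-biased 1-vinylcyclohexene diene without touching the acetate.

Step 5
Reactants: 7 (R)-(+)-citronellic acid
Product: 8 tert-butyl (3R)-3,7-dimethyloct-6-enoate
Conditions: Cl3CC(=NH)Ot-Bu, CH2Cl2–cyclohexane, rt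
Reagents that add atoms: tert-butyl 2,2,2-trichloroacetimidate, CC(C)(C)OC(=N)C(Cl)(Cl)Cl
Why: Imidate esterification gives a tert-butyl ester that survives all later steps and can be removed by acid at the end without touching the acetate.

Step 6
Reactants: 8 tert-butyl (3R)-3,7-dimethyloct-6-enoate
Product: 10 tert-butyl (3R)-3-methyl-6-oxohexanoate, via ozonide 9 (not isolated)
Conditions: O3, CH2Cl2, −78 °C; then PPh3, −78 °C → rt
Reagents that add atoms: ozone, [O-][O+]=O
Why: Ozonolysis with reductive work-up cleaves the trisubstituted alkene to the aldehyde whose carbonyl carbon becomes C9; the C13 stereocentre is remote and untouched.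

Step 7
Reactants: 10 tert-butyl (3R)-3-methyl-6-oxohexanoate
Product: 12 tert-butyl (3R)-3-methyl-7-oxoheptanoate, via enol ether 11 (not isolated)
Conditions: Ph3P(CH2OMe)Cl, KOt-Bu, THF, 0 °C; then 1 M HCl (aq), THF, rt
Reagents that add atoms: (methoxymethyl)triphenylphosphonium chloride, COC[P+](c1ccccc1)(c1ccccc1)c1ccccc1.[Cl-]; water, O
Why: Wittig methoxymethylenation and enol ether hydrolysis add the one carbon (future C20) that the aldehyde homologation needs.

Step 8
Reactants: 12 tert-butyl (3R)-3-methyl-7-oxoheptanoate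
Product: 13 tert-butyl (3R)-6-formyl-3-methylhept-6-enoate
Conditions: CH2O (37 % aq), pyrrolidine (10 mol %), EtCO2H (10 mol %), i-PrOH, 45 °C
Reagents that add atoms: formaldehyde, C=O
Why: Amine-catalysed Mannich condensation and elimination (α-methylenation of an aldehyde) gives the 2-alkylacrolein dienophile, with the new CH2 as C8 and the α-carbon as C9.

Step 9
Reactants: 6 [(1R,4S)-2-ethenyl-1-methyl-4-(prop-1-en-2-yl)cyclohex-2-en-1-yl]methyl acetate; 13 tert-butyl (3R)-6-formyl-3-methylhept-6-enoate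
Product: 14 tert-butyl (3R)-5-[(1S,5R,8S,8aR)-5-(acetyloxymethyl)-1-formyl-5-methyl-8-(prop-1-en-2-yl)-1,2,3,5,6,7,8,8a-octahydronaphthalen-1-yl]-3-methylpentanoate
Conditions: Me2AlCl (2.5 equiv), CH2Cl2, −78 → −40 °C; cold 1 M HCl quench
Reagents that add atoms: none
Why: Lewis-acid-promoted Diels–Alder reaction: the unsubstituted diene terminus C7 bonds to the acrolein CH2 (C8) and C10 to the α-carbon (C9), the aldehyde sits endo (so the future C20 is β, cis to the C10–C1 bond, and the chain is α), and the dienophile adds to the face opposite the C1 isopropenyl group, which sets C9 and C10 relative to the carvone-derived centres.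

Step 10
Reactants: 14 tert-butyl (3R)-5-[(1S,5R,8S,8aR)-5-(acetyloxymethyl)-1-formyl-5-methyl-8-(prop-1-en-2-yl)-1,2,3,5,6,7,8,8a-octahydronaphthalen-1-yl]-3-methylpentanoate
Product: 16 tert-butyl (3R)-5-[(1R,5R,8S,8aS)-5-(acetyloxymethyl)-1,5-dimethyl-8-(prop-1-en-2-yl)-1,2,3,5,6,7,8,8a-octahydronaphthalen-1-yl]-3-methylpentanoate, via tosylhydrazone 15 (not isolated)
Conditions: TsNHNH2, EtOH, 50 °C; solvent switch; catecholborane, CHCl3, 0 °C → rt; then NaOAc·3H2O, reflux
Reagents that add atoms: none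
Why: Tosylhydrazone reduction (hydride addition, loss of sulfinate and N2 from the diazene) turns the neopentyl aldehyde into the C20 methyl under conditions that spare both esters and all three alkenes.

Step 11
Reactants: 16 tert-butyl (3R)-5-[(1R,5R,8S,8aS)-5-(acetyloxymethyl)-1,5-dimethyl-8-(prop-1-en-2-yl)-1,2,3,5,6,7,8,8a-octahydronaphthalen-1-yl]-3-methylpentanoate
Product: 17 tert-butyl (3R)-5-[(1R,5R,8S,8aS)-5-(acetyloxymethyl)-1,5-dimethyl-3-oxo-8-(prop-1-en-2-yl)-1,2,3,5,6,7,8,8a-octahydronaphthalen-1-yl]-3-methylpentanoate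
Conditions: CrO3, 3,5-dimethylpyrazole, CH2Cl2, −20 °C
Reagents that add atoms: chromium trioxide, O=[Cr](=O)=O
Why: Allylic oxidation of the ring CH2 (C7) next to the trisubstituted C5=C6 bond gives the Δ5-7-ketone, as in the oxidation of Δ5-steroids and of valencene to nootkatone, where an isopropenyl group survives.

Step 12
Reactants: 17 tert-butyl (3R)-5-[(1R,5R,8S,8aS)-5-(acetyloxymethyl)-1,5-dimethyl-3-oxo-8-(prop-1-en-2-yl)-1,2,3,5,6,7,8,8a-octahydronaphthalen-1-yl]-3-methylpentanoate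
Product: 19 tert-butyl (3R)-5-[(1R,5R,8aS)-5-(acetyloxymethyl)-1,5-dimethyl-3-oxo-1,2,3,5,6,7,8,8a-octahydronaphthalen-1-yl]-3-methylpentanoate, via methoxy hydroperoxide 18 (not isolated)
Conditions: O3, MeOH, −78 °C; then PhSH, FeSO4·7H2O, −78 °C → rt
Reagents that add atoms: none
Why: Ozonolysis and radical hydrodealkenylation: ozone attacks only the electron-rich isopropenyl group (the enone C=C is deactivated), ferrous ion turns the α-methoxy hydroperoxide into an alkoxy radical whose β-scission expels methyl acetate, and the C1 radical takes hydrogen from PhSH, so the control element is removed and C1 becomes CH2.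

Step 13
Reactants: 19 tert-butyl (3R)-5-[(1R,5R,8aS)-5-(acetyloxymethyl)-1,5-dimethyl-3-oxo-1,2,3,5,6,7,8,8a-octahydronaphthalen-1-yl]-3-methylpentanoate
Product: 20 tert-butyl (3R)-5-[(1S,5R,8aS)-5-(acetyloxymethyl)-1,5-dimethyl-2-methylidene-3-oxo-1,2,3,5,6,7,8,8a-octahydronaphthalen-1-yl]-3-methylpentanoate
Conditions: (CH2O)n, i-Pr2NH2 CF3CO2, CF3CO2H (10 mol %), THF, reflux
Reagents that add atoms: paraformaldehyde (formaldehyde source), C=O
Why: Mannich condensation and elimination at the only α′-CH2 (C8) installs C17 as an exocyclic methylene without strong base, so the acetate, the tert-butyl ester and the C9 and C10 centres are untouched.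

Step 14
Reactants: 20 tert-butyl (3R)-5-[(1S,5R,8aS)-5-(acetyloxymethyl)-1,5-dimethyl-2-methylidene-3-oxo-1,2,3,5,6,7,8,8a-octahydronaphthalen-1-yl]-3-methylpentanoate
Product: 21 tert-butyl (3R)-5-[(1S,2R,5R,8aS)-5-(acetyloxymethyl)-1,2,5-trimethyl-3-oxo-1,2,3,5,6,7,8,8a-octahydronaphthalen-1-yl]-3-methylpentanoate
Conditions: H2 (1 atm), RhCl(PPh3)3 (5 mol %), benzene, rt
Reagents that add atoms: none
Why: Homogeneous hydrogenation reduces only the unhindered exocyclic enone C=C and delivers hydrogen to the α face of C8, anti to the axial C9 methyl group, giving the 8β (equatorial) methyl group.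

Step 15
Reactants: 21 tert-butyl (3R)-5-[(1S,2R,5R,8aS)-5-(acetyloxymethyl)-1,2,5-trimethyl-3-oxo-1,2,3,5,6,7,8,8a-octahydronaphthalen-1-yl]-3-methylpentanoate
Product: 22 (3R)-5-[(1S,2R,5R,8aS)-5-(acetyloxymethyl)-1,2,5-trimethyl-3-oxo-1,2,3,5,6,7,8,8a-octahydronaphthalen-1-yl]-3-methylpentanoic acid
Conditions: CF3CO2H, CH2Cl2, 0 °C
Reagents that add atoms: none
Why: Acidolysis of the tert-butyl ester (loss of 2-methylpropene) frees the C15 acid under cold, base-free conditions that leave the primary acetate and the C8 centre alone.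

## Compound list

1 | (S)-(+)-carvone, (5S)-2-methyl-5-(prop-1-en-2-yl)cyclohex-2-en-1-one | CC1=CC[C@H](C(C)=C)CC1=O | starting material
2 | lithium (5S)-2-methyl-5-(prop-1-en-2-yl)cyclohex-1-en-1-olate | [Li+].[O-]C1=C(C)CC[C@H](C(C)=C)C1 | intermediate
3 | (2S,5S)-2-(hydroxymethyl)-2-methyl-5-(prop-1-en-2-yl)cyclohexan-1-one | OC[C@]1(C)CC[C@H](C(C)=C)CC1=O | intermediate
4 | [(1S,4S)-1-methyl-2-oxo-4-(prop-1-en-2-yl)cyclohexyl]methyl acetate | CC(=O)OC[C@]1(C)CC[C@H](C(C)=C)CC1=O | intermediate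
5 | [(1S,4S)-1-methyl-4-(prop-1-en-2-yl)-2-(trifluoromethanesulfonyloxy)cyclohex-2-en-1-yl]methyl acetate | CC(=O)OC[C@]1(C)CC[C@H](C(C)=C)C=C1OS(=O)(=O)C(F)(F)F | intermediate
6 | [(1R,4S)-2-ethenyl-1-methyl-4-(prop-1-en-2-yl)cyclohex-2-en-1-yl]methyl acetate | CC(=O)OC[C@]1(C)CC[C@H](C(C)=C)C=C1C=C | intermediate
7 | (R)-(+)-citronellic acid, (3R)-3,7-dimethyloct-6-enoic acid | CC(C)=CCC[C@@H](C)CC(=O)O | starting material
8 | tert-butyl (3R)-3,7-dimethyloct-6-enoate | CC(C)=CCC[C@@H](C)CC(=O)OC(C)(C)C | intermediate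
9 | tert-butyl (3R)-5-(5,5-dimethyl-1,2,4-trioxolan-3-yl)-3-methylpentanoate (ozonide, epimers at the ring CH) | CC1(C)OOC(CC[C@@H](C)CC(=O)OC(C)(C)C)O1 | intermediate
10 | tert-butyl (3R)-3-methyl-6-oxohexanoate | O=CCC[C@@H](C)CC(=O)OC(C)(C)C | intermediate
11 | tert-butyl (3R)-7-methoxy-3-methylhept-6-enoate (E/Z mixture) | COC=CCC[C@@H](C)CC(=O)OC(C)(C)C | intermediate
12 | tert-butyl (3R)-3-methyl-7-oxoheptanoate | O=CCCC[C@@H](C)CC(=O)OC(C)(C)C | intermediate
13 | tert-butyl (3R)-6-formyl-3-methylhept-6-enoate | O=CC(=C)CC[C@@H](C)CC(=O)OC(C)(C)C | intermediate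
14 | tert-butyl (3R)-5-[(1S,5R,8S,8aR)-5-(acetyloxymethyl)-1-formyl-5-methyl-8-(prop-1-en-2-yl)-1,2,3,5,6,7,8,8a-octahydronaphthalen-1-yl]-3-methylpentanoate | CC(=O)OC[C@]1(C)CC[C@H](C(C)=C)[C@@H]2C1=CCC[C@@]2(C=O)CC[C@@H](C)CC(=O)OC(C)(C)C | intermediate
15 | N-tosylhydrazone of 14 (C20 carbon as CH=N–NHTs) | CC(=O)OC[C@]1(C)CC[C@H](C(C)=C)[C@@H]2C1=CCC[C@@]2(C=NNS(=O)(=O)c3ccc(C)cc3)CC[C@@H](C)CC(=O)OC(C)(C)C | intermediate
16 | tert-butyl (3R)-5-[(1R,5R,8S,8aS)-5-(acetyloxymethyl)-1,5-dimethyl-8-(prop-1-en-2-yl)-1,2,3,5,6,7,8,8a-octahydronaphthalen-1-yl]-3-methylpentanoate | CC(=O)OC[C@]1(C)CC[C@H](C(C)=C)[C@@H]2C1=CCC[C@@]2(C)CC[C@@H](C)CC(=O)OC(C)(C)C | intermediate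
17 | tert-butyl (3R)-5-[(1R,5R,8S,8aS)-5-(acetyloxymethyl)-1,5-dimethyl-3-oxo-8-(prop-1-en-2-yl)-1,2,3,5,6,7,8,8a-octahydronaphthalen-1-yl]-3-methylpentanoate | CC(=O)OC[C@]1(C)CC[C@H](C(C)=C)[C@@H]2C1=CC(=O)C[C@@]2(C)CC[C@@H](C)CC(=O)OC(C)(C)C | intermediate
18 | tert-butyl (3R)-5-[(1R,5R,8S,8aS)-5-(acetyloxymethyl)-8-(1-hydroperoxy-1-methoxyethyl)-1,5-dimethyl-3-oxo-1,2,3,5,6,7,8,8a-octahydronaphthalen-1-yl]-3-methylpentanoate (epimers at the peroxy carbon) | CC(=O)OC[C@]1(C)CC[C@H](C(C)(OC)OO)[C@@H]2C1=CC(=O)C[C@@]2(C)CC[C@@H](C)CC(=O)OC(C)(C)C | intermediate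
19 | tert-butyl (3R)-5-[(1R,5R,8aS)-5-(acetyloxymethyl)-1,5-dimethyl-3-oxo-1,2,3,5,6,7,8,8a-octahydronaphthalen-1-yl]-3-methylpentanoate | CC(=O)OC[C@]1(C)CCC[C@@H]2C1=CC(=O)C[C@@]2(C)CC[C@@H](C)CC(=O)OC(C)(C)C | intermediate
20 | tert-butyl (3R)-5-[(1S,5R,8aS)-5-(acetyloxymethyl)-1,5-dimethyl-2-methylidene-3-oxo-1,2,3,5,6,7,8,8a-octahydronaphthalen-1-yl]-3-methylpentanoate | CC(=O)OC[C@]1(C)CCC[C@@H]2C1=CC(=O)C(=C)[C@@]2(C)CC[C@@H](C)CC(=O)OC(C)(C)C | intermediate
21 | tert-butyl (3R)-5-[(1S,2R,5R,8aS)-5-(acetyloxymethyl)-1,2,5-trimethyl-3-oxo-1,2,3,5,6,7,8,8a-octahydronaphthalen-1-yl]-3-methylpentanoate | CC(=O)OC[C@]1(C)CCC[C@@H]2C1=CC(=O)[C@H](C)[C@@]2(C)CC[C@@H](C)CC(=O)OC(C)(C)C | intermediate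
22 | (3R)-5-[(1S,2R,5R,8aS)-5-(acetyloxymethyl)-1,2,5-trimethyl-3-oxo-1,2,3,5,6,7,8,8a-octahydronaphthalen-1-yl]-3-methylpentanoic acid (CNP0210381.1) | CC(=O)OC[C@]1(C)CCC[C@@H]2C1=CC(=O)[C@H](C)[C@@]2(C)CC[C@@H](C)CC(=O)O | target

## Step count and risks

Total steps: 15. Longest linear sequence: 11 steps (steps 1–4 then 9–15, or steps 5–8 then 9–15).

Steps most likely to fail:

Step 9. The cycloaddition joins a quaternary C9 to a C10 that is flanked by the isopropenyl-bearing C1, so it may be slow. Me2AlCl can also close the product aldehyde onto the nearby isopropenyl group in a carbonyl-ene reaction, or erode the endo and facial selectivity. The fallback sets out from 13 (with 6) and comes back at 14. Compound 13 is treated with 1,2-bis(trimethylsilyloxy)ethane and catalytic TMSOTf in CH2Cl2 at −78 °C to give tert-butyl (3R)-6-(1,3-dioxolan-2-yl)-3-methylhept-6-enoate F1. F1 and 6 then undergo an ionic Diels–Alder reaction through the dioxolenium allyl cation (TMSOTf 5 mol %, 2,6-di-tert-butylpyridine, CH2Cl2, −78 °C; the catalytic loading and low temperature spare the tert-butyl ester). This gives tert-butyl (3R)-5-[(1S,5R,8S,8aR)-5-(acetyloxymethyl)-1-(1,3-dioxolan-2-yl)-5-methyl-8-(prop-1-en-2-yl)-1,2,3,5,6,7,8,8a-octahydronaphthalen-1-yl]-3-methylpentanoate F2, which cannot undergo the ene closure. Hydrolysis with pyridinium p-toluenesulfonate in wet acetone returns 14.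

Step 11. The chromium oxidant may abstract the tertiary allylic C10–H or attack the isopropenyl group instead of the C7 methylene. The fallback sets out from 16 and comes back at 17. One equivalent of mCPBA (NaHCO3, CH2Cl2, −20 °C) epoxidises the more electron-rich trisubstituted C5=C6 bond to the 5α,6α-epoxide of 16 F3 (drawn for α attack; either epoxide face converges on 17). PhSeSePh/NaBH4 in EtOH opens it at the secondary C6 to the 5α-hydroxy-6β-phenylselanyl derivative of 16 F4. H2O2 then gives selenoxide elimination, which can only go toward C7, to the 5α-hydroxy-6-ene derived from 16 F5. Oxidative 1,3-transposition of this tertiary allylic alcohol with C5H5NH[CrO3Cl] in CH2Cl2 gives 17.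

Step 13 (with the face selectivity used in step 14). Methylenation at the neopentyl-type C8 methylene may be slow or may go through the extended dienol. The fallback sets out from 19 and comes back at 21, skipping 20. Kinetic α′-deprotonation with LiN(i-Pr)2 (THF, −78 °C) and MeI alkylates anti to the axial C9 methyl group. This gives tert-butyl (3R)-5-[(1S,2S,5R,8aS)-5-(acetyloxymethyl)-1,2,5-trimethyl-3-oxo-1,2,3,5,6,7,8,8a-octahydronaphthalen-1-yl]-3-methylpentanoate F6, the 8α-methyl epimer. A second deprotonation with LiN(i-Pr)2 at −78 °C and kinetic protonation with 2,6-di-tert-butyl-4-methylphenol, again from the α face, inverts C8 and gives 21.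

Further compounds
F1 | step 9 | tert-butyl (3R)-6-(1,3-dioxolan-2-yl)-3-methylhept-6-enoate | C=C(C1OCCO1)CC[C@@H](C)CC(=O)OC(C)(C)C
F2 | step 9 | tert-butyl (3R)-5-[(1S,5R,8S,8aR)-5-(acetyloxymethyl)-1-(1,3-dioxolan-2-yl)-5-methyl-8-(prop-1-en-2-yl)-1,2,3,5,6,7,8,8a-octahydronaphthalen-1-yl]-3-methylpentanoate | CC(=O)OC[C@]1(C)CC[C@H](C(C)=C)[C@@H]2C1=CCC[C@@]2(C3OCCO3)CC[C@@H](C)CC(=O)OC(C)(C)C
F3 | step 11 | 5α,6α-epoxide of 16 | CC(=O)OC[C@]1(C)CC[C@H](C(C)=C)[C@@H]2[C@]13O[C@H]3CC[C@@]2(C)CC[C@@H](C)CC(=O)OC(C)(C)C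
F4 | step 11 | 5α-hydroxy-6β-phenylselanyl derivative of 16 | CC(=O)OC[C@]1(C)CC[C@H](C(C)=C)[C@@H]2[C@@]1(O)[C@H]([Se]c3ccccc3)CC[C@@]2(C)CC[C@@H](C)CC(=O)OC(C)(C)C
F5 | step 11 | 5α-hydroxy-6-ene derived from 16 | CC(=O)OC[C@]1(C)CC[C@H](C(C)=C)[C@@H]2[C@@]1(O)C=CC[C@@]2(C)CC[C@@H](C)CC(=O)OC(C)(C)C
F6 | step 13 | tert-butyl (3R)-5-[(1S,2S,5R,8aS)-5-(acetyloxymethyl)-1,2,5-trimethyl-3-oxo-1,2,3,5,6,7,8,8a-octahydronaphthalen-1-yl]-3-methylpentanoate | CC(=O)OC[C@]1(C)CCC[C@@H]2C1=CC(=O)[C@@H](C)[C@@]2(C)CC[C@@H](C)CC(=O)OC(C)(C)C
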